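**Plan**
- Cuts: first the two C(sp)–C5(thienyl) bonds (twofold Sonogashira coupling). Each ethynyl group is then traced back to a CH2CHO arm, and the two arms are rejoined as the C=C bond of a cyclohexene. Last, the C3–C4 bond of the cyclobutane is cut to a 1,4-diiodide.
- Enabling feature: C3 and C4 of the four-membered ring are bare CH2 groups, and stereocentres C1 and C2 each carry a two-carbon alkyne arm. C1, C2 and these four alkyne carbons can therefore be drawn as one cyclohexene ring that holds C1 and C2 trans while C3–C4 is closed.
- Forward ring order: cyclohexene by Diels–Alder reaction, then cyclobutane by anionic C3–C4 closure to a trans-fused bicyclo[4.2.0]octene. The six-membered ring is then opened by ozonolysis, the arms are turned into alkynes, and the bithiophenes are attached.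
- Stereochemistry: the trans relationship comes from the E geometry of a fumarate. The absolute sense comes from its (−)-menthyl ester groups in one Lewis-acid-promoted cycloaddition. No later step makes or breaks a bond at C1 or C2.

Key step: step 6

Assumption: the aluminium-promoted cycloaddition of the fumarate of (1R,2S,5R)-menthol is taken to favour the (1S,2S) adduct; if the sense proved opposite, (1S,2R,5S)-menthol would be used with no other change.
Remark: the descriptors change from S,S to R,R in step 8 only because the unsaturated arm then outranks the ring carbon in the CIP order; the spatial arrangement is unchanged.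

**Step 1**
Reactants: 1 fumaric acid; 2 (1R,2S,5R)-menthol
Product: 3 bis[(1R,2S,5R)-menthyl] fumarate
Conditions: 2 (2.1 equiv), p-TsOH·H2O (5 mol %), toluene, reflux, Dean–Stark trap
Reagents that add atoms: none
Why: Fischer esterification driven by azeotropic removal of water; the carbinol C–O bond of menthol is not broken, so the auxiliary keeps its configuration and the E alkene is retained.

**Step 2**
Reactants: 3 bis[(1R,2S,5R)-menthyl] fumarate; 4 buta-1,3-diene
Product: 5 bis[(1R,2S,5R)-menthyl] (1S,2S)-cyclohex-4-ene-1,2-dicarboxylate
Conditions: 4 (excess), i-Bu2AlCl (2 equiv), hexane–toluene, −40 °C; 1 M HCl quench; crystallisation or chromatography to remove the minor diastereomer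
Reagents that add atoms: none
Why: Lewis-acid-promoted asymmetric Diels–Alder reaction in which aluminium coordination fixes both enoate units s-trans, so that the two menthyl groups of the C2-symmetric dienophile shield the same alkene face; butadiene adds to the open face and sets both centres together as S,S, and suprafacial addition to the E alkene makes them trans.

**Step 3**
Reactants: 5 bis[(1R,2S,5R)-menthyl] (1S,2S)-cyclohex-4-ene-1,2-dicarboxylate
Product: 6 [(1S,2S)-cyclohex-4-ene-1,2-diyl]dimethanol
Conditions: LiAlH4, THF, 0 °C → rt; aq. NaOH work-up; menthol recovered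
Reagents that add atoms: none
Why: Standard LiAlH4 ester reduction, in which hydride delivery outruns enolisation so the two stereocentres are kept, the isolated alkene is inert and the auxiliary is released.

**Step 4**
Reactants: 6 [(1S,2S)-cyclohex-4-ene-1,2-diyl]dimethanol
Product: 7 [(1S,2S)-cyclohex-4-ene-1,2-diyl]bis(methylene) dimethanesulfonate
Conditions: MsCl (2.4 equiv), Et3N (3 equiv), CH2Cl2, 0 °C
Reagents that add atoms: methanesulfonyl chloride, CS(=O)(=O)Cl
Why: Sulfonylation of two primary alcohols changes only O–H bonds, and fast double mesylation in the cold leaves no free hydroxyl to close a tetrahydrofuran on the neighbouring arm.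

**Step 5**
Reactants: 7 [(1S,2S)-cyclohex-4-ene-1,2-diyl]bis(methylene) dimethanesulfonate
Product: 8 (4S,5S)-4,5-bis(iodomethyl)cyclohex-1-ene
Conditions: NaI (6 equiv), acetone, reflux, dark
Reagents that add atoms: sodium iodide, [Na+].[I-]
Why: Finkelstein reaction, an SN2 displacement at two primary carbons driven by precipitation of sodium mesylate, with the stereocentres one atom away from the reacting carbons.

**Step 6**
Reactants: 8 (4S,5S)-4,5-bis(iodomethyl)cyclohex-1-ene
Product: 10 (1S,6S)-bicyclo[4.2.0]oct-3-ene, via iodomethyl alkyllithium 9 (not isolated)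
Conditions: t-BuLi (2.1 equiv, slow addition), pentane–Et2O 3:2, 0.05 M, −78 °C → rt; H2O quench; solvents distilled off through a column, 10 kept as a pentane concentrate
Reagents that add atoms: none
Why: t-BuLi exchanges one of the two homotopic C–I bonds through an iodine ate complex to give the primary alkyllithium 9, while the second equivalent consumes the t-BuI released so that it cannot quench 9. The carbanionic CH2 of 9 then displaces the iodide of the neighbouring arm in an intramolecular SN2 reaction, a 4-exo-tet closure that makes the C7–C8 bond of 10, which is the C3–C4 bond of the cyclobutane of the target. The closest known reaction type is the intramolecular Wurtz-type cyclisation of 1,4-diiodoalkanes to cyclobutanes by lithium–iodine exchange in pentane–ether. No stereocentre is formed, and since bonds change only at the two exocyclic methylene carbons, the S,S configuration from step 2 is carried through and dictates the trans ring fusion. The selectivity needed is chemoselectivity for single exchange and closure over double exchange, Grob-type cleavage of the C4–C5 bond and intermolecular coupling; the gauche diequatorial arms of the half-chair hold the two reacting carbons close, and slow addition of the base to a cold dilute solution keeps t-BuLi scarce while 9 closes. The ring alkene stands in a 4-pentenyl relationship to the C–Li bond, for which no favourable carbolithiation mode exists, so it should survive.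

**Step 7**
Reactants: 10 (1S,6S)-bicyclo[4.2.0]oct-3-ene
Product: 12 2,2'-[(1S,2S)-cyclobutane-1,2-diyl]diacetaldehyde, via secondary ozonide 11 (not isolated)
Conditions: O3, CH2Cl2, −78 °C; then Me2S, −78 °C → rt; used without storage
Reagents that add atoms: ozone, [O-][O+]=O
Why: Ozonolysis by the Criegee mechanism with reductive work-up cleaves the only π bond and opens the six-membered ring into two CH2CHO arms, whose enolisable positions are the arm CH2 groups and not the ring stereocentres.

**Step 8**
Reactants: 12 2,2'-[(1S,2S)-cyclobutane-1,2-diyl]diacetaldehyde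
Product: 14 (1R,2R)-1,2-diethynylcyclobutane, via bis(enol nonaflate) 13 (not isolated)
Conditions: n-C4F9SO2F (NfF, 2.4 equiv), t-BuN=P(NC4H8)3 (P1 phosphazene base, 5 equiv, added last), DMF, −20 °C → rt; extraction into pentane, kept as a titrated solution
Reagents that add atoms: none
Why: Known one-pot conversion of enolisable aldehydes into terminal alkynes by enolate O-sulfonylation with NfF and base-induced E2 loss of nonaflate; the leaving group sits on the terminal carbon so only an alkyne can form, and intramolecular aldol closure is disfavoured because it would need a trans-fused bicyclo[3.2.0]heptane.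

**Step 9**
Reactants: 14 (1R,2R)-1,2-diethynylcyclobutane; 15 5-bromo-2,2'-bithiophene
Product: 16 cardopatine
Conditions: 15 (2.3 equiv), PdCl2(PPh3)2 (5 mol %), CuI (10 mol %), Et3N–THF, degassed, 50 °C, dark
Reagents that add atoms: none
Why: Twofold Sonogashira coupling (oxidative addition of the C–Br bond to zerovalent palladium formed in situ from the divalent precatalyst, transmetalation from the copper acetylide, reductive elimination), run with an amine base too weak to touch the propargylic stereocentres.

**Compound list**
1 | fumaric acid | OC(=O)/C=C/C(=O)O | starting material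
2 | (1R,2S,5R)-menthol | CC(C)[C@@H]1CC[C@@H](C)C[C@H]1O | starting material
3 | bis[(1R,2S,5R)-menthyl] fumarate | CC(C)[C@@H]1CC[C@@H](C)C[C@H]1OC(=O)/C=C/C(=O)O[C@@H]1C[C@H](C)CC[C@H]1C(C)C | intermediate
4 | buta-1,3-diene | C=CC=C | starting material
5 | bis[(1R,2S,5R)-menthyl] (1S,2S)-cyclohex-4-ene-1,2-dicarboxylate | CC(C)[C@@H]1CC[C@@H](C)C[C@H]1OC(=O)[C@H]2CC=CC[C@@H]2C(=O)O[C@@H]1C[C@H](C)CC[C@H]1C(C)C | intermediate
6 | [(1S,2S)-cyclohex-4-ene-1,2-diyl]dimethanol | OC[C@H]1CC=CC[C@@H]1CO | intermediate
7 | [(1S,2S)-cyclohex-4-ene-1,2-diyl]bis(methylene) dimethanesulfonate | CS(=O)(=O)OC[C@H]1CC=CC[C@@H]1COS(C)(=O)=O | intermediate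
8 | (4S,5S)-4,5-bis(iodomethyl)cyclohex-1-ene | C1[C@@H]([C@@H](CI)CC=C1)CI | intermediate
9 | {[(1S,6S)-6-(iodomethyl)cyclohex-3-en-1-yl]methyl}lithium | [Li]C[C@H]1CC=CC[C@@H]1CI | intermediate
10 | (1S,6S)-bicyclo[4.2.0]oct-3-ene, trans ring fusion | C1[C@@H]2CC[C@H]2CC=C1 | intermediate
11 | secondary ozonide of 10: a 1,2,4-trioxolane whose two carbons are former C3 and C4 of 10, cyclobutane unchanged, acetal carbons unassigned | C1[C@@H]2CC[C@H]2CC3OOC1O3 | intermediate
12 | 2,2'-[(1S,2S)-cyclobutane-1,2-diyl]diacetaldehyde | O=CC[C@@H]1CC[C@H]1CC=O | intermediate
13 | [(1R,2R)-cyclobutane-1,2-diyl]di(ethene-2,1-diyl) bis(nonafluorobutane-1-sulfonate), expected as an E/Z mixture | FC(F)(F)C(F)(F)C(F)(F)C(F)(F)S(=O)(=O)OC=C[C@@H]1CC[C@H]1C=COS(=O)(=O)C(F)(F)C(F)(F)C(F)(F)C(F)(F)F | intermediate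
14 | (1R,2R)-1,2-diethynylcyclobutane | C#C[C@@H]1CC[C@H]1C#C | intermediate
15 | 5-bromo-2,2'-bithiophene | Brc1ccc(-c2cccs2)s1 | starting material
16 | cardopatine, 5,5''-[(1R,2R)-cyclobutane-1,2-diyldi(ethyne-2,1-diyl)]bis(2,2'-bithiophene) | C(#C[C@@H]1CC[C@H]1C#Cc1ccc(-c2cccs2)s1)c1ccc(-c2cccs2)s1 | target

Total step count: 9.
Longest linear sequence: 9 steps, from 1 to 16. Compounds 2, 4 and 15 enter as purchased materials.

**Steps most likely to fail**

Step 6. The extra strain of the trans fusion may slow the closure. The alkyllithium could then fragment in a Grob sense across the C4–C5 bond, or both iodides could be exchanged before the ring forms. The fallback sets out from 8 and returns at 10, and it replaces the unstabilised carbanion by a sulfone-stabilised one that forms the same bond.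
- One equivalent of PhSO2Na in DMF should give (4S,5S)-4-(iodomethyl)-5-[(phenylsulfonyl)methyl]cyclohex-1-ene F1, with unreacted 8 recycled.
- LiHMDS in THF (−78 → 0 °C) deprotonates next to sulfur. The long-lived carbanion alkylates the remaining CH2I in a 4-exo-tet closure to (1R,6S)-7-(phenylsulfonyl)bicyclo[4.2.0]oct-3-ene F2, trans-fused, either C7 epimer.
- Reductive desulfonylation with sodium amalgam and Na2HPO4 in MeOH then delivers 10.

Step 8. Three processes could go wrong: self-condensation of the dialdehyde under the strong base, sluggish syn elimination from E-configured enol sulfonate units, or base-induced alkyne-to-allene migration that would erode the propargylic stereocentres. The fallback sets out from 12 and returns at 14, and it avoids enolate chemistry altogether.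
- Deoxygenative gem-dibromination of both aldehydes with (PhO)3P and Br2 in CH2Cl2 (−78 °C → rt) should give (1S,2S)-1,2-bis(2,2-dibromoethyl)cyclobutane F3.
- Fourfold dehydrobromination with t-BuOK in THF at 0 °C then gives 14.

Step 9. The risks are Glaser-type oxidative coupling of the diyne under copper, stalling after the first coupling because oxidative addition of the electron-rich bromothiophene is slow, and evaporative loss of the volatile diyne on warming. The fallback sets out from 14 and returns at 16, and it changes the nucleophile.
- Double deprotonation with n-BuLi (THF, −78 °C) and quenching with Bu3SnCl should give the non-volatile (1R,2R)-1,2-bis[(tributylstannyl)ethynyl]cyclobutane F4.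
- A copper-free and amine-free twofold Stille coupling of this stannane with 15 (Pd(PPh3)4, toluene, 80 °C) leads to 16.

**Further compounds**
F1 | step 6 | (4S,5S)-4-(iodomethyl)-5-[(phenylsulfonyl)methyl]cyclohex-1-ene | O=S(=O)(c1ccccc1)C[C@H]1CC=CC[C@@H]1CI
F2 | step 6 | (1R,6S)-7-(phenylsulfonyl)bicyclo[4.2.0]oct-3-ene, trans-fused, C7 unassigned | C1[C@@H]2C(S(=O)(=O)c3ccccc3)C[C@H]2CC=C1
F3 | step 8 | (1S,2S)-1,2-bis(2,2-dibromoethyl)cyclobutane | BrC(Br)C[C@@H]1CC[C@H]1CC(Br)Br
F4 | step 9 | (1R,2R)-1,2-bis[(tributylstannyl)ethynyl]cyclobutane | CCCC[Sn](CCCC)(CCCC)C#C[C@@H]1CC[C@H]1C#C[Sn](CCCC)(CCCC)CCCC
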